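**Retrosynthetic overview**

1. Target 28 is a C19 gibberellin (19,10-lactone, 7-acid, 16-ene) with 2β-, 3β- and 11β-hydroxyls. The C2/C3 diol is traced back to a C3 ketone (exo hydroxylation of its C2 enolate, then hydride from the lactone side), which comes from ring A ketol 23.
2. Ring A (C3–C4 bond) and the lactone (C4–C5 bond) are disconnected together to acrylate aldehyde 21. The enabling feature: C4 of ring A carries both the C18 methyl and the C19 lactone carbonyl, and C19–O–C10 bridges ring A across C5. An acrylate on the C10 oxygen is therefore a double C4 donor (C4=C18 of an α-methylene lactone is a latent C4 enolate), and the C1–C3 aldehyde arm on C10 lies over the exo face of that lactone, within reach of C4.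
3. 21 comes from tricyclic enone ester 16 (rings B, C, D) by Grignard addition of the C1–C3 arm to the C10 ketone and acryloylation.
4. Ring B of 16 arises by Dieckmann closure (C5–C10) and dehydrogenation; ring D and the C8 quaternary center by intramolecular Hosomi–Sakurai addition of a C13 allylsilane to a 2-carbomethoxy enone; ring C is cyclohex-2-enone, with C13 set by rhodium/(S)-BINAP 1,4-addition.
5. Order of ring formation: C (bought), D (step 6), B (step 9), lactone then ring A (both in step 15, ring A last).

Key step: step 15

Remark: gibberellane locants (C1–C19) are used; β is the face of the hydrogens on C5 and C9, the C7 carboxyl and the C15–C16 bridge, and the lactone bridge is α. Compounds 9–15 are carried as mixtures at C6 (and C9 where noted); these centers are erased or equilibrated later. Reagent 17 is bought as a THF solution.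

**Step 1**
Reactants: 1 (2-bromoprop-2-en-1-yl)trimethylsilane
Product: 2 alkenyl pinacol boronate
Conditions: PdCl2(PPh3)2 (3 mol %), PPh3, KOPh, bis(pinacolato)diboron, toluene, 50 °C
Reagents that add atoms: bis(pinacolato)diboron, CC1(C)OB(OC1(C)C)B1OC(C)(C)C(C)(C)O1
Why: Miyaura borylation of an alkenyl bromide; the allylsilane should be inert to the palladium/phenoxide system, as in other cross-couplings of this bromide.

**Step 2**
Reactants: 2 alkenyl pinacol boronate; 3 cyclohex-2-en-1-one
Product: 4 (3S)-3-[3-(trimethylsilyl)prop-1-en-2-yl]cyclohexan-1-one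
Conditions: [RhCl(C8H12)]2 (1.5 mol %; C8H12 = cycloocta-1,5-diene), (S)-BINAP (3.3 mol %), KOH (10 mol %), dioxane/H2O 10:1, 60 °C
Reagents that add atoms: none
Why: Hayashi–Miyaura rhodium-catalysed asymmetric 1,4-addition; the (S)-BINAP–rhodium alkenyl species should add to one enantioface of the enone and set C13 (S), the only center from which all others are relayed.

**Step 3**
Reactants: 4 (3S)-ketone; 5 dimethyl carbonate
Product: 6 β-keto ester
Conditions: NaH (2.2 equiv), THF, 65 °C; AcOH quench
Reagents that add atoms: none
Why: Claisen C-acylation under thermodynamic control should occur at the α-carbon remote from the C13 substituent (C9), giving the stabilised β-keto ester enolate; C13 is not epimerisable.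

**Step 4**
Reactants: 6 β-keto ester
Product: 7 2-carbomethoxy enone
Conditions: NaH (1.05 equiv), THF, 0 °C; PhS(Cl)=N-t-Bu (1.1 equiv), −78 → 0 °C
Reagents that add atoms: none
Why: Mukaiyama dehydrogenation; the sodium enolate is sulfenylated at C9 by the sulfinimidoyl chloride and the adduct undergoes syn-elimination toward C8, the reagent reacting with the enolate far faster than with the allylsilane.

**Step 5**
Reactants: 7 2-carbomethoxy enone; 8 dimethyl succinate
Product: 10 alkylidene β-keto ester, via lithium enolate 9 (not isolated)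
Conditions: LiN(iPr)2 (1.1 equiv), 8, THF, −78 °C; add 7; then PhS(Cl)=N-t-Bu, −78 → 0 °C; aq. NH4Cl
Reagents that add atoms: none
Why: Michael addition of the succinate enolate to C8 of the doubly activated alkene, then Mukaiyama dehydrogenation of the resulting β-keto ester enolate in the same flask, should restore the C8=C9 alkene now bearing the C6/C7/C5 unit; the C6 center formed is irrelevant because it is erased in step 11.

**Step 6**
Reactants: 10 alkylidene β-keto ester
Product: 11 bicyclo[3.2.1]octane keto triester
Conditions: TiCl4 (1.1 equiv), CH2Cl2, −78 °C; aq. NaHCO3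
Reagents that add atoms: none
Why: intramolecular Hosomi–Sakurai reaction; TiCl4 chelates the β-keto ester and the allylsilane on C13 can reach C8 only on its own face, so ring D (with its exocyclic methylene) and the C8 quaternary center are set by C13, with 1,4- over 1,2-addition favoured by the chelated acceptor and the lower strain of the bicyclo[3.2.1]octane.

**Step 7**
Reactants: 11 bicyclo[3.2.1]octane keto triester
Product: 12 11β-alcohol
Conditions: NaBH4, MeOH, −40 °C
Reagents that add atoms: none
Why: borohydride reduction of the β-keto ester ketone; hydride should attack C11 from the exo face (side of the one-carbon bridge C14), away from the C15–C16 bridge, giving the axial 11β-alcohol as in reductions of bicyclo[3.2.1]octan-3-ones.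

**Step 8**
Reactants: 12 11β-alcohol
Product: 13 11β-silyl ether
Conditions: TBSOTf, 2,6-lutidine, CH2Cl2, −78 → 0 °C
Reagents that add atoms: tert-butyldimethylsilyl trifluoromethanesulfonate, CC(C)(C)[Si](C)(C)OS(=O)(=O)C(F)(F)F
Why: silyl ether formation with the triflate is needed for the hindered axial alcohol; no stereocenter is touched.

**Step 9**
Reactants: 13 11β-silyl ether
Product: 14 tricyclic β-keto diester
Conditions: LiN(SiMe3)2 (2.5 equiv), THF, −78 → −20 °C; aq. NH4Cl
Reagents that add atoms: none
Why: Dieckmann condensation; the kinetic enolate of the least hindered ester methylene (C5) attacks the ester carbonyl on C9 (C10) to close ring B (5-exo-trig), driven by deprotonation of the product, while the low temperature avoids β-elimination of the C11 silyloxy group.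

**Step 10**
Reactants: 14 tricyclic β-keto diester
Product: 15 tricyclic keto ester
Conditions: LiCl, H2O (2 equiv), DMSO, 130 °C
Reagents that add atoms: none
Why: Krapcho dealkoxycarbonylation removes only the β-keto ester carboxyl on C5; under these conditions C9 (now α to the C10 ketone) should equilibrate to the more stable hydrindanone that is cis-fused to ring C, with the C9 hydrogen β.

**Step 11**
Reactants: 15 tricyclic keto ester
Product: 16 tricyclic enone ester
Conditions: LiN(iPr)2, THF, −78 °C; PhS(Cl)=N-t-Bu, −78 °C; aq. NH4Cl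
Reagents that add atoms: none
Why: kinetic enolisation at the C5 methylene rather than the ring-fusion C9, followed by Mukaiyama dehydrogenation toward C6, should give the 4-oxo-2-enoate and remove the C6 mixture.

**Step 12**
Reactants: 16 tricyclic enone ester; 17 [2-(1,3-dioxolan-2-yl)ethyl]magnesium bromide
Product: 18 tertiary alcohol
Conditions: CeCl3 (anhydrous), THF, −78 °C; aq. NH4Cl
Reagents that add atoms: none
Why: cerium-mediated Grignard 1,2-addition to the cyclopentenone carbonyl; the reagent should approach C10 anti to the adjacent C9–C11 bond (convex face of the cis-fused B/C system), placing the C1–C3 arm β and the oxygen α.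

**Step 13**
Reactants: 18 tertiary alcohol; 19 acryloyl chloride
Product: 20 acrylate
Conditions: KN(SiMe3)2, THF, −78 °C; then 19; aq. NH4Cl
Reagents that add atoms: none
Why: O-acylation of the potassium alkoxide is the reliable way to esterify a hindered tertiary alcohol; no stereocenter changes.

**Step 14**
Reactants: 20 acrylate
Product: 21 acrylate aldehyde
Conditions: PPTS (cat.), acetone/H2O 10:1, 55 °C
Reagents that add atoms: water, O
Why: mild acetal hydrolysis; the secondary silyl ether, the tertiary acrylate (its allylic cation is destabilised by the ester on C6) and the exocyclic alkene should survive.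

**Step 15**
Reactants: 21 acrylate aldehyde
Product: 23 ring A ketol lactone (C3 epimers), via methylene lactone aldehyde 22 (not isolated)
Conditions: PMe3 (30 mol %), THF, 23 °C; then [(Ph3P)CuH]6 (0.5 equiv), toluene, −40 → 0 °C; aq. NH4Cl
Reagents that add atoms: none
Why: Proposed new method: PMe3 adds to the acrylate terminus, the C4 enolate so formed attacks C5 of the enoate (5-exo-trig, cis-fused γ-lactone), and proton transfer with loss of PMe3 gives α-methylene lactone 22; [(Ph3P)CuH]6 then delivers hydride to C18 and the copper enolate, formed only at C4, adds to the C3 aldehyde (6-(enolexo)-exo-trig, ring A). The closest known reaction types are the phosphine-catalysed intramolecular Rauhut–Currier cyclisation of tethered enone/enoate pairs and the copper hydride reductive aldol cyclisation of unsaturated esters onto tethered carbonyls, which have not been combined in one flask or run through an ester tether. C5 is set by the tether (the acyl group on the C10 oxygen reaches C5 only on its own face, so the hydrogen on C5 is cis to the C1 arm), C6 by protonation of the ester enolate and equilibration to the ester trans to the new C5–C4 bond, and C4 by the bridge geometry, because the aldehyde arm on C10 can reach the enolate only from the face cis to C10–C1, which places C18 (born from the acrylate CH2) on the ring B face. C3 forms as an epimer mixture that is erased in step 16. The step needs hydride delivery to the methylene lactone rather than to the aldehyde or the saturated esters, which the high acceptor reactivity of a 1,1-disubstituted α-methylene lactone at −40 °C should secure. It also needs a C4 rather than a C6 enolate and an un-enolised aldehyde, both secured by generating the enolate through conjugate reduction in the absence of base.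

**Step 16**
Reactants: 23 ring A ketol lactone (C3 epimers)
Product: 24 3-ketone
Conditions: Dess–Martin periodinane, NaHCO3, CH2Cl2, 0 → 23 °C
Reagents that add atoms: none
Why: Dess–Martin oxidation converges both C3 epimers to one β-keto lactone, which cannot enolise toward the quaternary C4.

**Step 17**
Reactants: 24 3-ketone
Product: 25 2β-hydroxy-3-ketone
Conditions: KN(SiMe3)2 (1.05 equiv), THF, −78 °C; 2-(phenylsulfonyl)-3-phenyloxaziridine; aq. NH4Cl at −78 °C
Reagents that add atoms: 2-(phenylsulfonyl)-3-phenyloxaziridine, O=S(=O)(c1ccccc1)N1OC1c1ccccc1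
Why: Davis enolate hydroxylation; C2 is the only enolisable position of the C3 ketone, and the oxaziridine should approach from the exo (β) face opposite the lactone bridge to give the equatorial 2β-hydroxyl, with low temperature and one equivalent of base avoiding C6 deprotonation and retro-Michael opening.

**Step 18**
Reactants: 25 2β-hydroxy-3-ketone
Product: 26 2β,3β-diol
Conditions: KBH(s-Bu)3 (2.5 equiv), THF, −78 °C; aq. NH4Cl
Reagents that add atoms: none
Why: bulky hydride reduction; attack along the equatorial trajectory, avoiding the syn-axial β-hydrogens on C1 and C5, should give the axial 3β-alcohol cis to the 2β-hydroxyl, the expected outcome for 3-oxo gibberellin lactones, and −78 °C suppresses retro-aldol of the aldolate.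

**Step 19**
Reactants: 26 2β,3β-diol
Product: 27 triol methyl ester
Conditions: HF·pyridine, pyridine/THF, 0 → 23 °C
Reagents that add atoms: none
Why: fluoride desilylation under buffered conditions spares the exocyclic alkene, the lactone and the retro-aldol-prone 3-hydroxy array.

**Step 20**
Reactants: 27 triol methyl ester
Product: 28 CNP0322347.1
Conditions: LiSPr, HMPA, 23 °C; then aq. HCl to pH 3
Reagents that add atoms: none
Why: SN2 demethylation of the hindered C7 methyl ester by thiolate, the standard ester cleavage in gibberellins, leaves the lactone and all stereocenters untouched.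

**Compound list**

1 | (2-bromoprop-2-en-1-yl)trimethylsilane | C=C(Br)C[Si](C)(C)C | starting material
2 | trimethyl[2-(4,4,5,5-tetramethyl-1,3,2-dioxaborolan-2-yl)prop-2-en-1-yl]silane | C=C(C[Si](C)(C)C)B1OC(C)(C)C(C)(C)O1 | intermediate
3 | cyclohex-2-en-1-one | O=C1C=CCCC1 | starting material
4 | (3S)-3-[3-(trimethylsilyl)prop-1-en-2-yl]cyclohexan-1-one | C=C(C[Si](C)(C)C)[C@@H]1CC(=O)CCC1 | intermediate
5 | dimethyl carbonate | COC(=O)OC | starting material
6 | methyl (4S)-2-oxo-4-[3-(trimethylsilyl)prop-1-en-2-yl]cyclohexane-1-carboxylate (C1 epimers and enol) | C=C(C[Si](C)(C)C)[C@@H]1CC(=O)C(C(=O)OC)CC1 | intermediate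
7 | methyl (4S)-6-oxo-4-[3-(trimethylsilyl)prop-1-en-2-yl]cyclohex-1-ene-1-carboxylate | C=C(C[Si](C)(C)C)[C@@H]1CC(=O)C(C(=O)OC)=CC1 | intermediate
8 | dimethyl butanedioate (dimethyl succinate) | COC(=O)CCC(=O)OC | starting material
9 | lithium (5S)-3-(1,4-dimethoxy-1,4-dioxobutan-2-yl)-2-(methoxycarbonyl)-5-[3-(trimethylsilyl)prop-1-en-2-yl]cyclohex-1-en-1-olate (epimers at the new sp3 carbons) | C=C(C[Si](C)(C)C)[C@@H]1CC([O-])=C(C(=O)OC)C(C(CC(=O)OC)C(=O)OC)C1.[Li+] | intermediate
10 | methyl (4S)-2-(1,4-dimethoxy-1,4-dioxobutan-2-yl)-6-oxo-4-[3-(trimethylsilyl)prop-1-en-2-yl]cyclohex-1-ene-1-carboxylate (both epimers at the succinate carbon) | C=C(C[Si](C)(C)C)[C@@H]1CC(=O)C(C(=O)OC)=C(C(CC(=O)OC)C(=O)OC)C1 | intermediate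
11 | dimethyl 2-[2-(methoxycarbonyl)-6-methylidene-3-oxobicyclo[3.2.1]octan-1-yl]butanedioate (rings C and D; C8 and C13 as in the target; C6 and C9 epimers) | C=C1C[C@]2(C(CC(=O)OC)C(=O)OC)C[C@H]1CC(=O)C2C(=O)OC | intermediate
12 | dimethyl 2-[3-hydroxy-2-(methoxycarbonyl)-6-methylidenebicyclo[3.2.1]octan-1-yl]butanedioate with the hydroxyl on the face of the two-carbon bridge (11β) | C=C1C[C@]2(C(CC(=O)OC)C(=O)OC)C[C@H]1C[C@H](O)C2C(=O)OC | intermediate
13 | 11β-tert-butyldimethylsilyl ether of 12 | C=C1C[C@]2(C(CC(=O)OC)C(=O)OC)C[C@H]1C[C@H](O[Si](C)(C)C(C)(C)C)C2C(=O)OC | intermediate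
14 | tricyclic β-keto diester (rings B, C, D; C10 ketone; CO2Me on C5 and on C6; 11β-OTBS; 16-methylene) | C=C1C[C@]23C[C@H]1C[C@H](O[Si](C)(C)C(C)(C)C)C2C(=O)C(C(=O)OC)C3C(=O)OC | intermediate
15 | tricyclic keto ester (C10 ketone; CO2Me on C6; cis B/C fusion with 9β-H; 11β-OTBS; C6 epimers) | C=C1C[C@]23C[C@H]1C[C@H](O[Si](C)(C)C(C)(C)C)[C@H]2C(=O)CC3C(=O)OC | intermediate
16 | tricyclic enone ester (C10 ketone conjugated with C5=C6; CO2Me on C6; 9β-H; 11β-OTBS; 16-methylene) | C=C1C[C@]23C[C@H]1C[C@H](O[Si](C)(C)C(C)(C)C)[C@H]2C(=O)C=C3C(=O)OC | intermediate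
17 | [2-(1,3-dioxolan-2-yl)ethyl]magnesium bromide (THF solution) | Br[Mg]CCC1OCCO1 | starting material
18 | tertiary alcohol (C10 α-OH; C10 β-[2-(1,3-dioxolan-2-yl)ethyl]; C5=C6 enoate) | C=C1C[C@]23C[C@H]1C[C@H](O[Si](C)(C)C(C)(C)C)[C@H]2[C@](O)(CCC4OCCO4)C=C3C(=O)OC | intermediate
19 | prop-2-enoyl chloride (acryloyl chloride) | C=CC(=O)Cl | starting material
20 | C10 acrylate of 18 | C=C1C[C@]23C[C@H]1C[C@H](O[Si](C)(C)C(C)(C)C)[C@H]2[C@](OC(=O)C=C)(CCC4OCCO4)C=C3C(=O)OC | intermediate
21 | acrylate aldehyde (C10 α-acryloyloxy; C10 β-(3-oxopropyl)) | C=C1C[C@]23C[C@H]1C[C@H](O[Si](C)(C)C(C)(C)C)[C@H]2[C@](OC(=O)C=C)(CCC=O)C=C3C(=O)OC | intermediate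
22 | methylene lactone aldehyde (19,10-lactone with exocyclic C4=C18; 5β-H; 6β-CO2Me; 3-oxopropyl arm on C10) | C=C1C[C@]23C[C@H]1C[C@H](O[Si](C)(C)C(C)(C)C)[C@H]2[C@@]4(CCC=O)OC(=O)C(=C)[C@H]4[C@@H]3C(=O)OC | intermediate
23 | ring A ketol lactone: pentacyclic 19,10-lactone 7-methyl ester with 3-OH (both epimers) and 11β-OTBS | C=C1C[C@]23C[C@H]1C[C@H](O[Si](C)(C)C(C)(C)C)[C@H]2[C@@]45CCC(O)[C@@](C)(C(=O)O4)[C@H]5[C@@H]3C(=O)OC | intermediate
24 | 3-ketone of 23 | C=C1C[C@]23C[C@H]1C[C@H](O[Si](C)(C)C(C)(C)C)[C@H]2[C@@]45CCC(=O)[C@@](C)(C(=O)O4)[C@H]5[C@@H]3C(=O)OC | intermediate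
25 | 2β-hydroxy-3-ketone | C=C1C[C@]23C[C@H]1C[C@H](O[Si](C)(C)C(C)(C)C)[C@H]2[C@@]45C[C@H](O)C(=O)[C@@](C)(C(=O)O4)[C@H]5[C@@H]3C(=O)OC | intermediate
26 | 2β,3β-diol (11β-OTBS; 7-methyl ester) | C=C1C[C@]23C[C@H]1C[C@H](O[Si](C)(C)C(C)(C)C)[C@H]2[C@@]45C[C@H](O)[C@H](O)[C@@](C)(C(=O)O4)[C@H]5[C@@H]3C(=O)OC | intermediate
27 | 2β,3β,11β-triol 7-methyl ester | C=C1C[C@]23C[C@H]1C[C@H](O)[C@H]2[C@@]45C[C@H](O)[C@H](O)[C@@](C)(C(=O)O4)[C@H]5[C@@H]3C(=O)OC | intermediate
28 | CNP0322347.1: 2β,3β,11β-trihydroxy C19 gibberellin 19,10-lactone 7-acid with a 16-methylene group | C=C1C[C@]23C[C@H]1C[C@H](O)[C@H]2[C@@]12C[C@H](O)[C@H](O)[C@@](C)(C(=O)O1)[C@H]2[C@@H]3C(=O)O | target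

**Step count and risks**

Total step count: 20. Longest linear sequence: 20 steps (fully linear from 1).

Steps most likely to fail:

1. Step 15 (proposed new method). The phosphine may not turn over because proton transfer is slow in an aprotic medium; the transient C6 enolate or the phosphonium enolate may attack the aldehyde; or the copper enolate may be quenched before ring closure, giving plain conjugate reduction. The fallback uses known chemistry, sets out from 18 and comes back at 23. Alcohol 18 is acylated with propanoyl chloride (KN(SiMe3)2, THF, −78 °C) to the C10 propanoate F1. KH in THF/DMF at 0 °C closes the lactone by intramolecular Michael addition of the propanoate enolate to C5, giving the lactone acetal F2 (C4 epimers). PPTS in aqueous acetone unmasks the lactone aldehyde F3. K2CO3 in methanol then closes ring A by base-mediated intramolecular aldol addition of the lactone enolate to give 23 as C3 epimers, which converge in step 16.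

2. Step 6. The allylsilane may add 1,2 to the C11 ketone (norbornane-type closure) or be protodesilylated by adventitious acid before it reaches C8. The fallback replaces the cationic closure by a radical one, setting out from 10 and coming back at 11. Bromodesilylation of 10 with N-bromosuccinimide (CH2Cl2, −78 °C) gives the allylic bromide F4. Slow addition of Bu3SnH and AIBN in benzene at 80 °C generates the symmetrical allyl radical, which cannot add to a carbonyl group and should cyclise 5-exo onto C8 of the doubly activated alkene to give 11 after hydrogen transfer to C9.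

3. Step 2. Transmetalation of the hindered α-substituted alkenyl boronate may be slow, so protodeboronation competes, or enantioselectivity may erode. The fallback installs the silicon after the stereocenter, setting out from 3 and coming back at 4. Addition of potassium trifluoro(prop-1-en-2-yl)borate to 3 under [RhCl(C8H12)]2/(S)-BINAP gives (3S)-3-(prop-1-en-2-yl)cyclohexan-1-one F5. Ketalisation with ethylene glycol (PPTS, benzene, reflux) gives the dioxolane F6. Allylic lithiation of the isopropenyl group (n-BuLi, TMEDA, hexane) and trapping with Me3SiCl gives the allylsilane ketal F7. PPTS in aqueous acetone returns 4.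

**Further compounds**

F1 | step 15 | C10 propanoate of 18 | C=C1C[C@]23C[C@H]1C[C@H](O[Si](C)(C)C(C)(C)C)[C@H]2[C@](OC(=O)CC)(CCC4OCCO4)C=C3C(=O)OC
F2 | step 15 | lactone acetal (19,10-lactone with C4-H and C18 methyl; C4 epimers; dioxolane arm on C10) | C=C1C[C@]23C[C@H]1C[C@H](O[Si](C)(C)C(C)(C)C)[C@H]2[C@@]4(CCC5OCCO5)OC(=O)C(C)[C@H]4[C@@H]3C(=O)OC
F3 | step 15 | lactone aldehyde (as F2 with 3-oxopropyl arm) | C=C1C[C@]23C[C@H]1C[C@H](O[Si](C)(C)C(C)(C)C)[C@H]2[C@@]4(CCC=O)OC(=O)C(C)[C@H]4[C@@H]3C(=O)OC
F4 | step 6 | methyl (4S)-4-(3-bromoprop-1-en-2-yl)-2-(1,4-dimethoxy-1,4-dioxobutan-2-yl)-6-oxocyclohex-1-ene-1-carboxylate | C=C(CBr)[C@@H]1CC(=O)C(C(=O)OC)=C(C(CC(=O)OC)C(=O)OC)C1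
F5 | step 2 | (3S)-3-(prop-1-en-2-yl)cyclohexan-1-one | C=C(C)[C@@H]1CC(=O)CCC1
F6 | step 2 | (7S)-7-(prop-1-en-2-yl)-1,4-dioxaspiro[4.5]decane | C=C(C)[C@@H]1CC2(OCCO2)CCC1
F7 | step 2 | trimethyl{2-[(7S)-1,4-dioxaspiro[4.5]decan-7-yl]prop-2-en-1-yl}silane | C=C(C[Si](C)(C)C)[C@@H]1CC2(OCCO2)CCC1
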